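A neighbour of this flask, the same charge read at 4.0 d, will be the second test of a ratio that we build here for the run to 25 h.

substrate 2.0 M; reagent in the second phase 1.40 M; time 25 h; volume of the second phase over the first 1.0

    reagent in the reaction phase ⇌ reagent in the second phase, rate k1*([reagent in the reaction phase] - [reagent in the second phase]/K1) per volume of the first phase (K1 = 0.34, k1 = 4.4 × 10⁻⁴ min⁻¹)
    substrate + reagent in the reaction phase → target (k2 = 3.9 × 10⁻⁴ M⁻¹ min⁻¹)
    substrate + target → side product (k3 = 1.7 × 10⁻⁴ M⁻¹ min⁻¹)
    reagent in the reaction phase + target ⇌ idle adduct, settled at all times (K4 = 1.5 M⁻¹)
    2 substrate → self-condensation product (k5 = 1.4 × 10⁻⁴ M⁻¹ min⁻¹)

- amount of target and idle adduct together at 25 h, in percent of the substrate charged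
- the change that raises the amount of target and idle adduct together at 25 h, in percent of the substrate charged most ("none" if none brings more than 2 percentage points) (Thursday's / Sunday's / none)
- amount of target and idle adduct together at 25 h, in percent of the substrate charged, after Sunday's

- percentages count the substrate that a species holds: one side product or self-condensation product counts as two
- target is meant together with its idle adduct
- two of one species on the left: rate k times its square, two consumed each time
- in the second phase: reagent in the second phase; everything else is in the first
- charges count per volume of the first phase; a concentration in a rate is the amount of a species over the volume of its own phase; every rate counts per litre of the first phase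
- run time (flask): 25 h

We turn the question round: what would make target, not self-condensation product, take the larger part of the substrate leaving? Let a be the free substrate as a fraction of its charge, and b the reagent in the reaction phase as a fraction of the reagent charge. Substrate goes to target at 3.9 × 10⁻⁴ M⁻¹ min⁻¹ times both concentrations, and to self-condensation at twice 1.4 × 10⁻⁴ M⁻¹ min⁻¹ times its own concentration squared. Target therefore leads when b/a exceeds 1.03, and we call this the crossover ratio: there, target takes half of the substrate leaving by these two steps.

On a first pass, a is one, and b heads for its balance with the second phase, 0.746 if nothing is consumed, which is short of the crossover. On a second pass we put back self-condensation as the one loss, so a falls to 0.543 by 25 h. The balance value over that a is 1.37, past the crossover. Reagent spent on target or held in idle adduct lowers b, and the balance value over a lies 0.347 above the crossover, so we expect this flask to end near the crossover, with target's share of the substrate leaving by the two steps rising from zero to about 0.5 and averaging m = 0.250. In this reckoning, with side product left aside, self-condensation takes 0.457 of the substrate, so we estimate target and idle adduct together at that times m/(1−m), or 15.2%. Thursday's halves the crossover ratio to 0.515, below the balance value, while Sunday's leaves it at 1.03, so we choose Thursday's. We made no figure for Sunday's.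

The forecast gives 16.2%, 19.6% after Sunday's, and Thursday's, holding that “Doubling the reagent charge doubles the feed and sustains it”.

The flask gives 15.7%, 19.4% after Sunday's, and Thursday's as best, worth 13 percentage points against 3.7 points. At 25.0 h this flask holds substrate at 42.6% and reagent in the reaction phase at 0.564 M, so b/a reads 0.945, below the crossover ratio of 1.03. In the neighbour read at 4.0 d, substrate stands at 9.84% and reagent in the reaction phase at 0.385 M, so b/a reads 2.79, above it, with target and idle adduct together at 28.2%.

The rate constants are assumed; the rest is arithmetic.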